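**Plan**

Labels: bicycle C1–C7 (C2 spiro carbon, C6 CMe2 bridge, C7 CH2 bridge); pyran ring O1', C3', C4'; arene C4a'–C8a'.
Retrosynthesis cuts C8'–CHO and C6'–acyl, then the spiro C2–O1' bond (retro oxa-6π electrocyclisation to an o-quinone methide, i.e. a 2-styryl carbinol), then C3–C4 and C2–C3 of the six-membered carbocycle (C3 = CH2 of methyl phenyl sulfone), then the C3'=C4' enone bond (aldol).
Forward: the cyclobutane comes from (1S,5S)-verbenone; the six-membered ring of the bicyclo[3.1.1]heptane is closed at C3–C4; the pyran ring follows by electrocyclisation; hydrogenation, acylation, deprotection and formylation finish the arene.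
Feature that makes the key event possible: C1 and C5 of the gem-dimethylcyclobutane are cis, so the ketone carbon C2 on C1 and the iodomethyl carbon C4 on C5 form a 1,5-bis-electrophile. C2 is flanked by two CH2 groups, so the missing ring atom C3 can enter as a sulfone-stabilised CH2 dinucleophile, and the sulfonyl group is removed afterwards.
Stereochemistry: C1 and C5 are bought with verbenone; C2 is set in step 10 by substrate control (O1' closes onto C2 anti to the gem-dimethyl bridge); the carbinol and sulfonyl centres made in the key step are temporary.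

Key step: step 7

Assumption: commercial (1S,5S)-(−)-verbenone is taken as enantiomerically pure; material of lower optical purity would be upgraded by recrystallisation at the stage of acid 2.

**Step 1**
Reactants: 1 (1S,5S)-(−)-verbenone [(1S,5S)-4,6,6-trimethylbicyclo[3.1.1]hept-3-en-2-one]
Product: 2 (1S,3R)-3-acetyl-2,2-dimethylcyclobutane-1-carboxylic acid (cis-pinononic acid)
Conditions: RuCl3·xH2O (2 mol%), NaIO4 (4.2 equiv), CCl4/MeCN/H2O, rt
Reagents that add atoms: sodium periodate [Na+].[O-]I(=O)(=O)=O; water O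
Why: Ruthenium tetroxide made in situ cleaves the enone C=C bond and the α-keto acid formed is decarboxylated oxidatively, a known degradation of verbenone that touches neither ring stereocentre, so the cis-1,3 cyclobutane and its absolute configuration come from the chiral pool.

**Step 2**
Reactants: 2 (1S,3R)-3-acetyl-2,2-dimethylcyclobutane-1-carboxylic acid
Product: 3 1-[(1R,3S)-3-(hydroxymethyl)-2,2-dimethylcyclobutyl]ethan-1-one
Conditions: BH3·SMe2 (1.1 equiv), THF, −15 → 0 °C; MeOH, then H2O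
Reagents that add atoms: none
Why: Borane reduces a carboxylic acid through its acyloxyborane much faster than a ketone, so this chemoselective reduction should leave the methyl ketone (partly present as its cyclic hemiketal) and both stereocentres unchanged.

**Step 3**
Reactants: 4 2,4,6-trihydroxybenzaldehyde
Product: 5 2-hydroxy-4,6-bis(methoxymethoxy)benzaldehyde
Conditions: MOMCl (2.1 equiv), i-Pr2NEt, CH2Cl2, 0 °C → rt
Reagents that add atoms: chloromethyl methyl ether COCCl
Why: O-alkylation (acetal formation) should take place at the two free phenols, while the hydroxyl hydrogen-bonded to the aldehyde is the least nucleophilic and should stay free.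

**Step 4**
Reactants: 5 2-hydroxy-4,6-bis(methoxymethoxy)benzaldehyde
Product: 6 2-(allyloxy)-4,6-bis(methoxymethoxy)benzaldehyde
Conditions: allyl bromide, K2CO3, DMF, rt
Reagents that add atoms: allyl bromide C=CCBr
Why: Williamson etherification masks the phenol that later becomes O1' as an allyl ether, which tolerates the organolithium steps and is removable under neutral conditions.

**Step 5**
Reactants: 3 1-[(1R,3S)-3-(hydroxymethyl)-2,2-dimethylcyclobutyl]ethan-1-one; 6 2-(allyloxy)-4,6-bis(methoxymethoxy)benzaldehyde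
Product: 7 (E)-3-[2-(allyloxy)-4,6-bis(methoxymethoxy)phenyl]-1-[(1R,3S)-3-(hydroxymethyl)-2,2-dimethylcyclobutyl]prop-2-en-1-one
Conditions: KOH, EtOH/H2O, 0 °C → rt
Reagents that add atoms: none
Why: In this Claisen–Schmidt condensation only the aldol on the methyl side can dehydrate, which should give the (E)-enone under thermodynamic control, and the mild conditions together with the greater stability of the cis-1,3 cyclobutane should hold the ketone α-stereocentre (no new stereocentre).

**Step 6**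
Reactants: 7 (E)-3-[2-(allyloxy)-4,6-bis(methoxymethoxy)phenyl]-1-[(1R,3S)-3-(hydroxymethyl)-2,2-dimethylcyclobutyl]prop-2-en-1-one
Product: 8 (E)-3-[2-(allyloxy)-4,6-bis(methoxymethoxy)phenyl]-1-[(1R,3S)-3-(iodomethyl)-2,2-dimethylcyclobutyl]prop-2-en-1-one
Conditions: I2, PPh3, imidazole, CH2Cl2, 0 °C → rt
Reagents that add atoms: iodine II
Why: Appel iodination converts the primary alcohol into the iodide by SN2 at a CH2 group (no stereocentre involved), and imidazole buffers the medium so that the MOM ethers should survive.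

**Step 7**
Reactants: 8 (E)-3-[2-(allyloxy)-4,6-bis(methoxymethoxy)phenyl]-1-[(1R,3S)-3-(iodomethyl)-2,2-dimethylcyclobutyl]prop-2-en-1-one
Product: 11 (1R,5R)-2-{(E)-2-[2-(allyloxy)-4,6-bis(methoxymethoxy)phenyl]ethenyl}-6,6-dimethyl-3-(phenylsulfonyl)bicyclo[3.1.1]heptan-2-ol (epimers at C2 and C3), via lithium alkoxide adduct 9 (not isolated), via dilithiated hydroxy sulfone 10 (not isolated)
Conditions: PhSO2CH3, n-BuLi, THF, −78 °C; add 8; then LiN(i-Pr)2, DMPU, −78 → −20 °C; aq. NH4Cl
Reagents that add atoms: methyl phenyl sulfone CS(=O)(=O)c1ccccc1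
Why: (Phenylsulfonyl)methyllithium adds 1,2 to the ketone carbon C2 of 8, the β-alkoxy sulfone 9 is deprotonated a second time at the sulfonyl carbon C3, and carbanion 10 displaces the primary iodide at C4 by SN2, so one CH2 unit is stitched between C2 and C4 and the six-membered carbocycle of the bicyclo[3.1.1]heptane is closed at the C3–C4 bond. The closest known reaction types are the C-alkylation of β-hydroxy sulfone dianions (the first half of a Julia sequence) and the cycloalkylation of sulfonyl carbanions with bis-electrophiles. The ring closes in the 6-exo-tet mode, which the cis-1,3 arrangement of the two arms on the cyclobutane makes geometrically easy and which, being irreversible, pays for the added strain of the bridged ring. C1 and C5 are carried over from 8 (C5 is not acidic, and C1–H is no longer enolisable once the carbonyl has reacted), while the new centres C2 and C3 form without control and are both erased in steps 8 and 10. The step needs 1,2-addition rather than 1,4-addition or enolisation, which the lithium counter-ion in THF at −78 °C and the electron-rich, doubly ortho-substituted β-aryl group should secure, and C- rather than O-alkylation, which the far higher nucleophilicity of the sulfonyl carbanion over the lithium alkoxide should secure. Intermolecular alkylation of the reagent by the β-branched iodide is slow at −78 °C, so addition to the carbonyl should come first.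

**Step 8**
Reactants: 11 (1R,5R)-2-{(E)-2-[2-(allyloxy)-4,6-bis(methoxymethoxy)phenyl]ethenyl}-6,6-dimethyl-3-(phenylsulfonyl)bicyclo[3.1.1]heptan-2-ol
Product: 12 (1R,5S)-2-{(E)-2-[2-(allyloxy)-4,6-bis(methoxymethoxy)phenyl]ethenyl}-6,6-dimethylbicyclo[3.1.1]heptan-2-ol (epimers at C2)
Conditions: Na(Hg) (6% Na), Na2HPO4, MeOH/THF, −20 °C
Reagents that add atoms: none
Why: Reductive desulfonylation by electron transfer from sodium amalgam cleaves the C3–S bond, and the carbanion should be protonated by methanol faster than it expels the poor alkoxide leaving group, so C3 becomes the ring CH2 and the tertiary allylic alcohol is kept.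

**Step 9**
Reactants: 12 (1R,5S)-2-{(E)-2-[2-(allyloxy)-4,6-bis(methoxymethoxy)phenyl]ethenyl}-6,6-dimethylbicyclo[3.1.1]heptan-2-ol
Product: 13 (1R,5S)-2-{(E)-2-[2-hydroxy-4,6-bis(methoxymethoxy)phenyl]ethenyl}-6,6-dimethylbicyclo[3.1.1]heptan-2-ol (epimers at C2)
Conditions: Pd(PPh3)4 (3 mol%), morpholine, THF, rt
Reagents that add atoms: none
Why: Zerovalent palladium ionises the aryl allyl ether to a π-allyl complex that morpholine intercepts (Tsuji–Trost deallylation), which should free the phenol under basic conditions that do not ionise the tertiary alcohol.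

**Step 10**
Reactants: 13 (1R,5S)-2-{(E)-2-[2-hydroxy-4,6-bis(methoxymethoxy)phenyl]ethenyl}-6,6-dimethylbicyclo[3.1.1]heptan-2-ol
Product: 15 (1R,2R,5S)-5',7'-bis(methoxymethoxy)-6,6-dimethylspiro[bicyclo[3.1.1]heptane-2,2'-chromene], via o-quinone methide 14 (not isolated)
Conditions: pyridinium p-toluenesulfonate (10 mol%), 4 Å molecular sieves, CH2Cl2, 0 °C → rt
Reagents that add atoms: none
Why: The doubly activated tertiary carbinol should ionise under mild acid to o-quinone methide 14, whose oxa-6π electrocyclisation (the classical route from 2-hydroxystyryl carbinols to 2H-chromenes) forms the C2–O1' bond on the face of the CH2 bridge, anti to the gem-dimethyl bridge whose inner methyl shields the other face, so the spiro centre is set under kinetic substrate control whatever the carbinol configuration of 13.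

**Step 11**
Reactants: 15 (1R,2R,5S)-5',7'-bis(methoxymethoxy)-6,6-dimethylspiro[bicyclo[3.1.1]heptane-2,2'-chromene]
Product: 16 (1R,2R,5S)-5',7'-bis(methoxymethoxy)-6,6-dimethylspiro[bicyclo[3.1.1]heptane-2,2'-chromane]
Conditions: H2 (1 atm), 5% Pd/C, EtOAc, rt
Reagents that add atoms: none
Why: Heterogeneous hydrogenation of the cis-disubstituted chromene alkene under neutral conditions should give the chroman without touching the MOM ethers or the tertiary ether (no stereocentre is formed).

**Step 12**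
Reactants: 16 (1R,2R,5S)-5',7'-bis(methoxymethoxy)-6,6-dimethylspiro[bicyclo[3.1.1]heptane-2,2'-chromane]
Product: 18 1-[(1R,2R,5S)-5',7'-bis(methoxymethoxy)-6,6-dimethylspiro[bicyclo[3.1.1]heptane-2,2'-chroman]-6'-yl]-3-methylbutan-1-one, via aryllithium 17 (not isolated)
Conditions: n-BuLi, THF, 0 °C; then N-methoxy-N,3-dimethylbutanamide, −78 °C → rt; aq. NH4Cl
Reagents that add atoms: N-methoxy-N,3-dimethylbutanamide CC(C)CC(=O)N(C)OC
Why: Directed ortho-metalation should remove the C6' hydrogen flanked by the two coordinating MOM ethers in preference to C8'–H next to the hindered ring oxygen, and the aryllithium is acylated once by the Weinreb amide through its chelated tetrahedral adduct.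

**Step 13**
Reactants: 18 1-[(1R,2R,5S)-5',7'-bis(methoxymethoxy)-6,6-dimethylspiro[bicyclo[3.1.1]heptane-2,2'-chroman]-6'-yl]-3-methylbutan-1-one
Product: 19 1-[(1R,2R,5S)-5',7'-dihydroxy-6,6-dimethylspiro[bicyclo[3.1.1]heptane-2,2'-chroman]-6'-yl]-3-methylbutan-1-one
Conditions: HCl (0.5 M in MeOH), 0 °C → rt
Reagents that add atoms: none
Why: Acid-catalysed transacetalisation to methanol cleaves MOM ethers ortho to a ketone readily, so conditions mild enough to spare the tertiary alkyl aryl ether should suffice.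

**Step 14**
Reactants: 19 1-[(1R,2R,5S)-5',7'-dihydroxy-6,6-dimethylspiro[bicyclo[3.1.1]heptane-2,2'-chroman]-6'-yl]-3-methylbutan-1-one
Product: 21 euglobal G3, (1R,2R,5S)-5',7'-dihydroxy-6,6-dimethyl-6'-(3-methylbutanoyl)spiro[bicyclo[3.1.1]heptane-2,2'-chromane]-8'-carbaldehyde, via iminium chloride 20 (not isolated)
Conditions: POCl3, DMF, MeCN, 0 °C → rt; then aq. NaOAc, rt → 40 °C
Reagents that add atoms: N,N-dimethylformamide CN(C)C=O; water O
Why: Vilsmeier–Haack formylation should occur at C8', the only free ring position and one activated by three oxygen substituents, and buffered hydrolysis of iminium 20 releases the aldehyde.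

**Compound list**

1 | (1S,5S)-(−)-verbenone | CC1=CC(=O)[C@H]2C[C@@H]1C2(C)C | starting material
2 | (1S,3R)-3-acetyl-2,2-dimethylcyclobutane-1-carboxylic acid | CC(=O)[C@@H]1C[C@H](C(=O)O)C1(C)C | intermediate
3 | 1-[(1R,3S)-3-(hydroxymethyl)-2,2-dimethylcyclobutyl]ethan-1-one | CC(=O)[C@@H]1C[C@H](CO)C1(C)C | intermediate
4 | 2,4,6-trihydroxybenzaldehyde | O=Cc1c(O)cc(O)cc1O | starting material
5 | 2-hydroxy-4,6-bis(methoxymethoxy)benzaldehyde | O=Cc1c(O)cc(OCOC)cc1OCOC | intermediate
6 | 2-(allyloxy)-4,6-bis(methoxymethoxy)benzaldehyde | O=Cc1c(OCC=C)cc(OCOC)cc1OCOC | intermediate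
7 | (E)-3-[2-(allyloxy)-4,6-bis(methoxymethoxy)phenyl]-1-[(1R,3S)-3-(hydroxymethyl)-2,2-dimethylcyclobutyl]prop-2-en-1-one | O=C(/C=C/c1c(OCC=C)cc(OCOC)cc1OCOC)[C@@H]1C[C@H](CO)C1(C)C | intermediate
8 | (E)-3-[2-(allyloxy)-4,6-bis(methoxymethoxy)phenyl]-1-[(1R,3S)-3-(iodomethyl)-2,2-dimethylcyclobutyl]prop-2-en-1-one | O=C(/C=C/c1c(OCC=C)cc(OCOC)cc1OCOC)[C@@H]1C[C@H](CI)C1(C)C | intermediate
9 | lithium (E)-4-[2-(allyloxy)-4,6-bis(methoxymethoxy)phenyl]-2-[(1R,3S)-3-(iodomethyl)-2,2-dimethylcyclobutyl]-1-(phenylsulfonyl)but-3-en-2-olate (both carbinol epimers) | [Li+].[O-]C(CS(=O)(=O)c1ccccc1)(/C=C/c1c(OCC=C)cc(OCOC)cc1OCOC)[C@@H]1C[C@H](CI)C1(C)C | intermediate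
10 | dilithium species of 9 lithiated at the sulfonyl carbon | [Li+].[Li+].[O-]C([CH-]S(=O)(=O)c1ccccc1)(/C=C/c1c(OCC=C)cc(OCOC)cc1OCOC)[C@@H]1C[C@H](CI)C1(C)C | intermediate
11 | (1R,5R)-2-{(E)-2-[2-(allyloxy)-4,6-bis(methoxymethoxy)phenyl]ethenyl}-6,6-dimethyl-3-(phenylsulfonyl)bicyclo[3.1.1]heptan-2-ol (epimers at C2 and C3) | OC1(/C=C/c2c(OCC=C)cc(OCOC)cc2OCOC)C(S(=O)(=O)c2ccccc2)C[C@H]2C[C@@H]1C2(C)C | intermediate
12 | (1R,5S)-2-{(E)-2-[2-(allyloxy)-4,6-bis(methoxymethoxy)phenyl]ethenyl}-6,6-dimethylbicyclo[3.1.1]heptan-2-ol (epimers at C2) | OC1(/C=C/c2c(OCC=C)cc(OCOC)cc2OCOC)CC[C@H]2C[C@@H]1C2(C)C | intermediate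
13 | (1R,5S)-2-{(E)-2-[2-hydroxy-4,6-bis(methoxymethoxy)phenyl]ethenyl}-6,6-dimethylbicyclo[3.1.1]heptan-2-ol (epimers at C2) | OC1(/C=C/c2c(O)cc(OCOC)cc2OCOC)CC[C@H]2C[C@@H]1C2(C)C | intermediate
14 | 6-{2-[6,6-dimethylbicyclo[3.1.1]heptan-2-ylidene]ethylidene}-3,5-bis(methoxymethoxy)cyclohexa-2,4-dien-1-one (bicyclic core as in 13) | O=C1C=C(OCOC)C=C(OCOC)C1=CC=C1CC[C@H]2C[C@@H]1C2(C)C | intermediate
15 | (1R,2R,5S)-5',7'-bis(methoxymethoxy)-6,6-dimethylspiro[bicyclo[3.1.1]heptane-2,2'-chromene] | COCOc1cc(OCOC)c2C=C[C@@]3(CC[C@H]4C[C@@H]3C4(C)C)Oc2c1 | intermediate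
16 | (1R,2R,5S)-5',7'-bis(methoxymethoxy)-6,6-dimethylspiro[bicyclo[3.1.1]heptane-2,2'-chromane] | COCOc1cc(OCOC)c2CC[C@@]3(CC[C@H]4C[C@@H]3C4(C)C)Oc2c1 | intermediate
17 | 6'-lithio derivative of 16 | COCOc1c([Li])c(OCOC)c2CC[C@@]3(CC[C@H]4C[C@@H]3C4(C)C)Oc2c1 | intermediate
18 | 1-[(1R,2R,5S)-5',7'-bis(methoxymethoxy)-6,6-dimethylspiro[bicyclo[3.1.1]heptane-2,2'-chroman]-6'-yl]-3-methylbutan-1-one | COCOc1c(C(=O)CC(C)C)c(OCOC)c2CC[C@@]3(CC[C@H]4C[C@@H]3C4(C)C)Oc2c1 | intermediate
19 | 1-[(1R,2R,5S)-5',7'-dihydroxy-6,6-dimethylspiro[bicyclo[3.1.1]heptane-2,2'-chroman]-6'-yl]-3-methylbutan-1-one | Oc1c(C(=O)CC(C)C)c(O)c2CC[C@@]3(CC[C@H]4C[C@@H]3C4(C)C)Oc2c1 | intermediate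
20 | N-{[(1R,2R,5S)-5',7'-dihydroxy-6,6-dimethyl-6'-(3-methylbutanoyl)spiro[bicyclo[3.1.1]heptane-2,2'-chroman]-8'-yl]methylidene}-N-methylmethanaminium chloride | C[N+](C)=Cc1c(O)c(C(=O)CC(C)C)c(O)c2CC[C@@]3(CC[C@H]4C[C@@H]3C4(C)C)Oc12.[Cl-] | intermediate
21 | euglobal G3, (1R,2R,5S)-5',7'-dihydroxy-6,6-dimethyl-6'-(3-methylbutanoyl)spiro[bicyclo[3.1.1]heptane-2,2'-chromane]-8'-carbaldehyde | CC(C)CC(=O)c1c(O)c(C=O)c2c(c1O)CC[C@@]1(CC[C@H]3C[C@@H]1C3(C)C)O2 | target

**Step count and risks**

Total step count: 14. Longest linear sequence: 12 steps (1, 2, 5–14; the branch 3, 4, 5–14 is equally long).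

Steps most likely to fail:

Step 7. Enolisation of the enone by the basic sulfonyl carbanion, retro-addition of alkoxide 9 before the second deprotonation, or O-alkylation by the tertiary alkoxide may prevent the ring closure. The fallback sets out from 3 and comes back at 12. Iodination of 3 (I2, PPh3, imidazole) gives 1-[(1R,3S)-3-(iodomethyl)-2,2-dimethylcyclobutyl]ethan-1-one F1. Its kinetic methyl enolate (LiN(SiMe3)2, THF, −78 → 0 °C) should close the same C3–C4 bond by intramolecular alkylation to give (1R,5S)-6,6-dimethylbicyclo[3.1.1]heptan-2-one F2. Aldehyde 6 is converted by Takai olefination (CrCl2, CHI3, THF) into 1-(allyloxy)-2-[(E)-2-iodoethenyl]-3,5-bis(methoxymethoxy)benzene F3. After iodine–lithium exchange (t-BuLi, Et2O, −78 °C) F3 adds to F2 to give carbinol 12 as a single C2 epimer.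

Step 10. The ionisation may stay reversible under acid, which would equilibrate the spiro centre, or the ring closure may show poor facial selectivity. The fallback sets out from 12 and comes back at 15, and replaces the cationic closure by an anionic one. Oxidative 1,3-transposition of 12 (Babler–Dauben oxidation with pyridinium chlorochromate, C5H5NH[CrO3Cl]) gives 1-[2-(allyloxy)-4,6-bis(methoxymethoxy)phenyl]-2-[6,6-dimethylbicyclo[3.1.1]heptan-2-ylidene]ethan-1-one F4. Deallylation (Pd(PPh3)4, morpholine) gives 2-[6,6-dimethylbicyclo[3.1.1]heptan-2-ylidene]-1-[2-hydroxy-4,6-bis(methoxymethoxy)phenyl]ethan-1-one F5. With K2CO3 in MeOH at 0 °C, F5 should close by kinetic oxa-Michael addition from the same face to (1R,2R,5S)-5',7'-bis(methoxymethoxy)-6,6-dimethylspiro[bicyclo[3.1.1]heptane-2,2'-chroman]-4'-one F6. NaBH4 gives (1R,2R,5S)-5',7'-bis(methoxymethoxy)-6,6-dimethylspiro[bicyclo[3.1.1]heptane-2,2'-chroman]-4'-ol F7, and dehydration (MsCl, Et3N) returns chromene 15.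

Step 14. The chelated, acyl-deactivated phenol may formylate slowly or on oxygen, and the acidic hydrolysis may open the tertiary alkyl aryl ether. The fallback sets out from 18 and comes back at 21. Bromination of 18 at its only free ring position (N-bromosuccinimide, MeCN, 0 °C) gives 1-[(1R,2R,5S)-8'-bromo-5',7'-bis(methoxymethoxy)-6,6-dimethylspiro[bicyclo[3.1.1]heptane-2,2'-chroman]-6'-yl]-3-methylbutan-1-one F8. Palladium-catalysed reductive carbonylation (Pd(OAc)2, di(1-adamantyl)-n-butylphosphine, CO/H2, TMEDA, toluene, 100 °C) gives (1R,2R,5S)-5',7'-bis(methoxymethoxy)-6,6-dimethyl-6'-(3-methylbutanoyl)spiro[bicyclo[3.1.1]heptane-2,2'-chromane]-8'-carbaldehyde F9. Cleavage of both MOM ethers under the conditions of step 13 gives 21.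

**Further compounds**

F1 | step 7 | 1-[(1R,3S)-3-(iodomethyl)-2,2-dimethylcyclobutyl]ethan-1-one | CC(=O)[C@@H]1C[C@H](CI)C1(C)C
F2 | step 7 | (1R,5S)-6,6-dimethylbicyclo[3.1.1]heptan-2-one | O=C1CC[C@H]2C[C@@H]1C2(C)C
F3 | step 7 | 1-(allyloxy)-2-[(E)-2-iodoethenyl]-3,5-bis(methoxymethoxy)benzene | I/C=C/c1c(OCC=C)cc(OCOC)cc1OCOC
F4 | step 10 | 1-[2-(allyloxy)-4,6-bis(methoxymethoxy)phenyl]-2-[6,6-dimethylbicyclo[3.1.1]heptan-2-ylidene]ethan-1-one (bicyclic core as in 12) | O=C(C=C1CC[C@H]2C[C@@H]1C2(C)C)c1c(OCC=C)cc(OCOC)cc1OCOC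
F5 | step 10 | 2-[6,6-dimethylbicyclo[3.1.1]heptan-2-ylidene]-1-[2-hydroxy-4,6-bis(methoxymethoxy)phenyl]ethan-1-one (bicyclic core as in 12) | O=C(C=C1CC[C@H]2C[C@@H]1C2(C)C)c1c(O)cc(OCOC)cc1OCOC
F6 | step 10 | (1R,2R,5S)-5',7'-bis(methoxymethoxy)-6,6-dimethylspiro[bicyclo[3.1.1]heptane-2,2'-chroman]-4'-one | COCOc1cc(OCOC)c2C(=O)C[C@@]3(CC[C@H]4C[C@@H]3C4(C)C)Oc2c1
F7 | step 10 | (1R,2R,5S)-5',7'-bis(methoxymethoxy)-6,6-dimethylspiro[bicyclo[3.1.1]heptane-2,2'-chroman]-4'-ol (either carbinol epimer) | COCOc1cc(OCOC)c2C(O)C[C@@]3(CC[C@H]4C[C@@H]3C4(C)C)Oc2c1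
F8 | step 14 | 1-[(1R,2R,5S)-8'-bromo-5',7'-bis(methoxymethoxy)-6,6-dimethylspiro[bicyclo[3.1.1]heptane-2,2'-chroman]-6'-yl]-3-methylbutan-1-one | COCOc1c(C(=O)CC(C)C)c(OCOC)c2CC[C@@]3(CC[C@H]4C[C@@H]3C4(C)C)Oc2c1Br
F9 | step 14 | (1R,2R,5S)-5',7'-bis(methoxymethoxy)-6,6-dimethyl-6'-(3-methylbutanoyl)spiro[bicyclo[3.1.1]heptane-2,2'-chromane]-8'-carbaldehyde | COCOc1c(C(=O)CC(C)C)c(OCOC)c2CC[C@@]3(CC[C@H]4C[C@@H]3C4(C)C)Oc2c1C=O
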